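**Retrosynthetic overview**

1. Target 10 ⇐ diol 9 (two acetylations) ⇐ hydroxy ester 8 (ester reduction) ⇐ Δ7 ester 7 (allylic oxidation at C17) ⇐ 8α-hydroxy ester 6 (loss of water from C8–OH).
2. Key disconnection C12–C13 of 6: the aldehyde carbon C12 of lactol 2 is made an alkyl-carbanion equivalent through its hydrazone and added to C3 of ethyl crotonate 3. Both carbons are natively electrophilic; N2 is lost, C12 ends as CH2, and C13 is set in the same bond formation.
3. Lactol 2 ⇐ (+)-sclareolide 1 by partial reduction.
4. Ring order: no carbocycle is formed. Rings A and B arrive trans-fused, with C5, C9 and C10 set, in 1; only the lactone ring is opened (steps 1–2).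

Assumption 1: labdane numbering is used throughout; the SMILES is read as (13S)-labd-7-ene-15,17-diyl diacetate of the normal series (5S,9R,10S; H-5α, H-9α, 10β-CH3).

Assumption 2: the sense of induction of the chiral bisphosphine in step 2 cannot be predicted with certainty; the route is written for the enantiomer of Me-BPE with which a first analytical run shows the 13S epimer of 6 in excess.

**Route**

Step 1
Reactants: 1 (+)-sclareolide
Product: 2 sclareolide lactol, (12ξ)-8α,12-epoxy-13,14,15,16-tetranorlabdan-12-ol
Conditions: i-Bu2AlH (1.1 equiv), CH2Cl2, −78 °C; aq. KNaC4H4O6 (potassium sodium tartrate)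
Reagents that add atoms: none
Why: Partial hydride reduction of the γ-lactone stops at the aluminium hemiacetal at −78 °C and gives the lactol on work-up (lactone-to-lactol reduction); no decalin stereocentre is touched and the anomeric C12 centre is erased in step 2.

Step 2
Reactants: 2 sclareolide lactol; 3 ethyl (E)-but-2-enoate (ethyl crotonate)
Product: 6 ethyl (13S)-8α-hydroxylabdan-15-oate, via open-chain C12 hydrazone 4 (not isolated), via C12 diazene adduct 5 (not isolated)
Conditions: N2H4·H2O (1.05 equiv), THF, 20 °C, 2 h; then 3 (3 equiv), [Ru(p-cymene)Cl2]2 (2.5 mol %), Me-BPE (6 mol %, the enantiomer that gives 6), K3PO4 (0.5 equiv), CsF (1 equiv), THF, 50 °C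
Reagents that add atoms: none
Why: Proposed new method: lactol 2 opens with hydrazine to hydrazone 4, whose N–H is deprotonated on divalent ruthenium so that C12 attacks C3 of the metal-bound crotonate through a cyclic transition state to give diazene 5, which loses N2 with protonation (Wolff–Kishner-type) and leaves C12 as CH2; replacing the achiral 1,2-bis(dimethylphosphino)ethane of the known reaction by the appropriate enantiomer of the C2-symmetric 1,2-bis(trans-2,5-dimethylphospholan-1-yl)ethane is expected to direct C12 to the Re face of crotonate C3 and so set C13 as S under catalyst control (the decalin centres are too remote to interfere), the closest known reaction type being the racemic [Ru(p-cymene)Cl2]2/bisphosphine-catalysed conjugate addition of aldehyde hydrazones, as alkyl-carbanion equivalents, to acrylates and related Michael acceptors (carbonyl umpolung).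

Step 3
Reactants: 6 ethyl (13S)-8α-hydroxylabdan-15-oate
Product: 7 ethyl (13S)-labd-7-en-15-oate
Conditions: conc. H2SO4 (0.3 equiv), EtOH, 20 °C, quenched at full conversion; AgNO3-impregnated silica
Reagents that add atoms: none
Why: Acid ionises the tertiary C8–OH to the C8 cation, which loses axial H7 faster than the hindered H9 or a methyl proton (E1 dehydration, the kinetic outcome also seen when cationic polyene cyclisations end as drim-7-enes), so the trisubstituted Δ7 alkene predominates; C9 keeps its configuration and the ethyl ester is inert in ethanol.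

Step 4
Reactants: 7 ethyl (13S)-labd-7-en-15-oate
Product: 8 ethyl (13S)-17-hydroxylabd-7-en-15-oate
Conditions: SeO2 (0.3 equiv), t-BuOOH (2.5 equiv, in decane), CH2Cl2, 20 °C
Reagents that add atoms: selenium dioxide, O=[Se]=O; tert-butyl hydroperoxide, CC(C)(C)OO (terminal oxidant)
Why: Riley allylic oxidation (ene reaction, then [2,3]-sigmatropic shift) acts at the more substituted alkene end on the methyl cis to H7, CH3 being preferred over the hindered tertiary C9–H, and returns the double bond to C7=C8; no stereocentre is formed and any over-oxidation at C17 is levelled by the hydride reduction of step 5.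

Step 5
Reactants: 8 ethyl (13S)-17-hydroxylabd-7-en-15-oate
Product: 9 (13S)-labd-7-ene-15,17-diol
Conditions: LiAlH4 (2 equiv), THF, 0 → 20 °C; H2O, aq. NaOH work-up
Reagents that add atoms: none
Why: LiAlH4 reduces the ethyl ester to the primary C15 alcohol (ester reduction) and leaves the isolated trisubstituted alkene and the allylic alcohol alone; no stereocentre is affected.

Step 6
Reactants: 9 (13S)-labd-7-ene-15,17-diol
Product: 10 (13S)-labd-7-ene-15,17-diyl diacetate
Conditions: Ac2O (3 equiv), pyridine, 4-(dimethylamino)pyridine (5 mol %), CH2Cl2, 20 °C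
Reagents that add atoms: acetic anhydride, CC(=O)OC(C)=O
Why: Both primary alcohols are acetylated under nucleophilic catalysis (4-(dimethylamino)pyridine-catalysed acylation), conditions that cannot epimerise C13 or move the Δ7 double bond.

**Compound list**

1 | (+)-sclareolide | O=C1C[C@H]2[C@](C)(O1)CC[C@H]3C(C)(C)CCC[C@]23C | starting material
2 | sclareolide lactol, (12ξ)-8α,12-epoxy-13,14,15,16-tetranorlabdan-12-ol | OC1C[C@H]2[C@](C)(O1)CC[C@H]3C(C)(C)CCC[C@]23C | intermediate
3 | ethyl (E)-but-2-enoate (ethyl crotonate) | C/C=C/C(=O)OCC | starting material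
4 | 8α-hydroxy-13,14,15,16-tetranorlabdan-12-al (E)-hydrazone | N/N=C/C[C@H]1[C@](C)(O)CC[C@H]2C(C)(C)CCC[C@]12C | intermediate
5 | ethyl 12-diazenyl-8α-hydroxylabdan-15-oate (C13 arranged as in 6; C12 epimers) | CCOC(=O)C[C@@H](C)C(N=N)C[C@H]1[C@](C)(O)CC[C@H]2C(C)(C)CCC[C@]12C | intermediate
6 | ethyl (13S)-8α-hydroxylabdan-15-oate | CCOC(=O)C[C@@H](C)CC[C@H]1[C@](C)(O)CC[C@H]2C(C)(C)CCC[C@]12C | intermediate
7 | ethyl (13S)-labd-7-en-15-oate | CCOC(=O)C[C@@H](C)CC[C@H]1C(C)=CC[C@H]2C(C)(C)CCC[C@]12C | intermediate
8 | ethyl (13S)-17-hydroxylabd-7-en-15-oate | CCOC(=O)C[C@@H](C)CC[C@H]1C(CO)=CC[C@H]2C(C)(C)CCC[C@]12C | intermediate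
9 | (13S)-labd-7-ene-15,17-diol | OCC[C@@H](C)CC[C@H]1C(CO)=CC[C@H]2C(C)(C)CCC[C@]12C | intermediate
10 | (13S)-labd-7-ene-15,17-diyl diacetate | CC(=O)OCC[C@@H](C)CC[C@H]1C(COC(C)=O)=CC[C@H]2C(C)(C)CCC[C@]12C | target

**Totals**

Total step count: 6. Longest linear sequence: 6 steps from 1 (the route is fully linear; 3 is bought).

**Steps most likely to fail**

Step 2 (key coupling). The β-methyl acceptor and the aliphatic hydrazone are at the edge of the known scope. Plain Wolff–Kishner reduction of C12 to a methyl group, azine formation and weak facial control at C13 are the likely failures. Fallback: the same C12–C13 bond is made with a nitronate as the acyl-anion equivalent and an organocatalyst that fixes C13. It sets out from lactol 2. NH2OH·HCl and NaOAc in EtOH give 8α-hydroxy-13,14,15,16-tetranorlabdan-12-al oxime F1. Oxidation with CF3CO3H (urea·H2O2, (CF3CO)2O, Na2HPO4, MeCN, 0 °C) gives 12-nitro-13,14,15,16-tetranorlabdan-8α-ol F2. Iminium-catalysed Michael addition of F2 to crotonaldehyde, with (S)-α,α-diphenylprolinol trimethylsilyl ether (10 mol %) and benzoic acid in MeOH, gives 8α-hydroxy-12-nitrolabdan-15-al F3; attack is on the Re face of the enal C3, so C13 is arranged as in 6, and the C12 epimers do not matter. NaClO2, NaH2PO4 and 2-methyl-2-butene in t-BuOH/H2O give 8α-hydroxy-12-nitrolabdan-15-oic acid F4. EtOH, EDC·HCl and 4-(dimethylamino)pyridine give ethyl 8α-hydroxy-12-nitrolabdan-15-oate F5. Radical denitration of F5 with Bu3SnH and AIBN in toluene at 110 °C comes back to the route at 6.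

Step 3 (regioselective dehydration). The C8 cation can also give the tetrasubstituted Δ8 alkene, the exocyclic alkene, or rearranged products on long acid contact. Fallback: the kinetic exocyclic alkene is made on purpose and oxidised with allylic transposition. It sets out from 6. SOCl2 and pyridine in CH2Cl2 at −78 °C give ethyl (13S)-labd-8(17)-en-15-oate F6. SeO2 (0.3 equiv) and t-BuOOH in CH2Cl2 give ethyl (13S)-7α-hydroxylabd-8(17)-en-15-oate F7, the oxygen being delivered to C7 from the α face. Ph3SiOReO3 (2 mol %) in Et2O at 0 °C moves the hydroxyl of F7 by 1,3-transposition to the primary position with the trisubstituted ring alkene. This comes back to the route at 8, so step 4 is bypassed as well.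

Step 4 (allylic oxidation). Attack at C9 or C6, over-oxidation and low conversion of the hindered alkene are possible. Fallback: C17 is functionalised by ene-type chlorination and acetolysis with allylic shift. It sets out from 7. Ca(OCl)2 and solid CO2 in CH2Cl2/H2O at 0 °C give ethyl (13S)-7α-chlorolabd-8(17)-en-15-oate F8, with chlorine on the less substituted alkene carbon and the double bond moved to C8=C17. AgOAc in AcOH at 20 °C ionises F8 to the allyl cation, which takes acetate at its primary end and gives ethyl (13S)-17-acetoxylabd-7-en-15-oate F9. The LiAlH4 conditions of step 5 reduce both ester groups of F9 and come back to the route at 9.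

**Further compounds**

F1 | step 2 | 8α-hydroxy-13,14,15,16-tetranorlabdan-12-al oxime | ON=CC[C@H]1[C@](C)(O)CC[C@H]2C(C)(C)CCC[C@]12C
F2 | step 2 | 12-nitro-13,14,15,16-tetranorlabdan-8α-ol | [O-][N+](=O)CC[C@H]1[C@](C)(O)CC[C@H]2C(C)(C)CCC[C@]12C
F3 | step 2 | 8α-hydroxy-12-nitrolabdan-15-al (C13 arranged as in 6; C12 epimers) | O=CC[C@@H](C)C([N+](=O)[O-])C[C@H]1[C@](C)(O)CC[C@H]2C(C)(C)CCC[C@]12C
F4 | step 2 | 8α-hydroxy-12-nitrolabdan-15-oic acid (C13 arranged as in 6; C12 epimers) | OC(=O)C[C@@H](C)C([N+](=O)[O-])C[C@H]1[C@](C)(O)CC[C@H]2C(C)(C)CCC[C@]12C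
F5 | step 2 | ethyl 8α-hydroxy-12-nitrolabdan-15-oate (C13 arranged as in 6; C12 epimers) | CCOC(=O)C[C@@H](C)C([N+](=O)[O-])C[C@H]1[C@](C)(O)CC[C@H]2C(C)(C)CCC[C@]12C
F6 | step 3 | ethyl (13S)-labd-8(17)-en-15-oate | CCOC(=O)C[C@@H](C)CC[C@H]1C(=C)CC[C@H]2C(C)(C)CCC[C@]12C
F7 | step 3 | ethyl (13S)-7α-hydroxylabd-8(17)-en-15-oate | CCOC(=O)C[C@@H](C)CC[C@H]1C(=C)[C@H](O)C[C@H]2C(C)(C)CCC[C@]12C
F8 | step 4 | ethyl (13S)-7α-chlorolabd-8(17)-en-15-oate | CCOC(=O)C[C@@H](C)CC[C@H]1C(=C)[C@H](Cl)C[C@H]2C(C)(C)CCC[C@]12C
F9 | step 4 | ethyl (13S)-17-acetoxylabd-7-en-15-oate | CCOC(=O)C[C@@H](C)CC[C@H]1C(COC(C)=O)=CC[C@H]2C(C)(C)CCC[C@]12C
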